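Numbering the cyclopentenone C1 (C=O), C2 (C–Br), C3, C4 (carbinol) and C5 (alkylidene carbon), the route rests on cutting the C4–C5 ring bond, the aldol bond of a β-hydroxy α-alkylidene ketone. The precursor is an acyclic C18 ynone–ketone, methyl 9,12-dioxooctadec-15-en-13-ynoate. A chiral copper hydride adds hydride to the alkyne and the allenolate carbon attacks the ketone, so one operation closes the five-membered ring, sets the (S)-carbinol and fixes the Z-exocyclic diene. The step exploits that C5 carries no hydrogen (the aldol cannot dehydrate) and that C4–OH lies β to the C1 carbonyl. Dehydrogenation, epoxidation and HBr then install the bromoenone.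

Key step: step 5

Remark on numbering: the cyclopentenone numbering above (C1–C5) is used in every Why line, also for intermediates.
Assumption: the enantiomer of the bisphosphine that delivers the (S)-carbinol is fixed in a trial run.

Step 1
Reactants: 1 (E)-pent-2-enal
Product: 2 (E)-hex-3-en-1-yne
Conditions: Me3SiCHN2, LiN(i-Pr)2, THF, −78 °C to rt; product kept as a solution
Reagents that add atoms: (trimethylsilyl)diazomethane, C[Si](C)(C)C=[N+]=[N-]
Why: Colvin rearrangement (one-carbon alkyne homologation): lithiated trimethylsilyldiazomethane adds 1,2 to the enal, Peterson elimination and loss of N2 give an alkylidene carbene, and its 1,2-hydride shift should furnish the terminal enyne with the E alkene untouched.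

Step 2
Reactants: 3 succinic anhydride
Product: 4 4-(ethylsulfanyl)-4-oxobutanoic acid
Conditions: EtSH, Et3N, DMAP (cat.), CH2Cl2, 0 °C to rt; 1 M HCl wash
Reagents that add atoms: ethanethiol, CCS
Why: DMAP-catalysed thiolysis (nucleophilic acyl substitution) of the symmetrical anhydride can open it in only one way and stops at the mono-thioester because the carboxylate formed is unreactive.

Step 3
Reactants: 4 4-(ethylsulfanyl)-4-oxobutanoic acid; 2 (E)-hex-3-en-1-yne
Product: 6 S-ethyl (E)-4-oxodec-7-en-5-ynethioate, via S-ethyl 4-chloro-4-oxobutanethioate 5 (not isolated)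
Conditions: (COCl)2, DMF (cat.), CH2Cl2, 0 °C to rt, evaporate; then 2, PdCl2(PPh3)2 (2 mol %), CuI (4 mol %), Et3N, THF, rt
Reagents that add atoms: none
Why: Acyl Sonogashira coupling: the acid chloride made in situ adds oxidatively to zerovalent palladium and couples with the copper acetylide of 2 far faster than the thioester can react, so the ynone should form with the C–S bond intact.

Step 4
Reactants: 7 methyl 8-bromooctanoate; 6 S-ethyl (E)-4-oxodec-7-en-5-ynethioate
Product: 9 methyl (E)-9,12-dioxooctadec-15-en-13-ynoate, via (8-methoxy-8-oxooctyl)zinc bromide 8 (not isolated)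
Conditions: Zn dust, LiCl, THF, 50 °C (from 7); then 6, PdCl2(PPh3)2 (5 mol %), toluene–THF, rt
Reagents that add atoms: none
Why: Fukuyama coupling: palladium inserts into the acyl–sulfur bond, the ester-bearing alkylzinc bromide transmetalates and reductive elimination gives the dialkyl ketone, while alkylzinc halides do not add to the ynone, the new ketone or the ester.

Step 5
Reactants: 9 methyl (E)-9,12-dioxooctadec-15-en-13-ynoate
Product: 11 methyl 8-[(1S,2Z)-1-hydroxy-3-oxo-2-[(2E)-pent-2-en-1-ylidene]cyclopentyl]octanoate, via diethoxy(methyl)silyl ether of the aldol 10 (not isolated)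
Conditions: Cu(OAc)2·H2O (5 mol %), SEGPHOS (5.5 mol %, the enantiomer that delivers the (S)-carbinol), (EtO)2MeSiH (1.1 equiv), toluene, −40 to −20 °C; then aq NH4F, MeOH
Reagents that add atoms: none
Why: The chiral monovalent copper hydride formed in situ adds H–Cu syn across the ynone (hydride to the alkyne carbon β to C1), and the resulting α-cuprio enone (C-bound copper allenolate) adds through C5 to the C4 ketone, after which σ-bond metathesis of the copper aldolate with the silane releases silyl ether 10 and regenerates Cu–H; the closest known reaction type is the copper hydride reductive aldol cyclisation of alkynones onto ketones, run here with a chiral bisphosphine as in asymmetric reductive aldol cyclisations of enone–ketones. The cyclopentane closes by 5-exo-trig addition of the vinylcopper carbon to the carbonyl, formally a 5-(enolendo)-exo-trig aldol of the kind 1,4-diketones undergo in cyclopentenone annulations, helped by the in-plane σ character of the C5–Cu bond. The C4 stereocentre should be set by the bisphosphine on copper, which differentiates the two faces of the copper-bound ketone (octanoate chain versus ring methylene). The exocyclic alkene geometry follows from syn hydrocupration and C–C bond formation anti to the butenyl group, which places H cis to C4 and the butenyl chain cis to C1=O. The step needs hydride delivery to the ynone rather than 1,2-reduction of either ketone or further reduction of the product, which the much higher electrophilicity of the ynone β-carbon, one equivalent of silane and low temperature should secure, and the aldol cannot dehydrate because C5 bears no hydrogen.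

Step 6
Reactants: 11 methyl 8-[(1S,2Z)-1-hydroxy-3-oxo-2-[(2E)-pent-2-en-1-ylidene]cyclopentyl]octanoate
Product: 12 methyl 8-[(1S,5Z)-1-hydroxy-4-oxo-5-[(2E)-pent-2-en-1-ylidene]cyclopent-2-en-1-yl]octanoate
Conditions: IBX, 4-methoxypyridine N-oxide, DMSO, 25 °C
Reagents that add atoms: none
Why: IBX dehydrogenation of a ketone: enolisation is possible only toward C2 because C5 bears no hydrogen, and oxidation of that enol with loss of a C3 hydrogen should give the cyclopentenone while the tertiary alcohol, ester and C4 centre stay untouched.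

Step 7
Reactants: 12 methyl 8-[(1S,5Z)-1-hydroxy-4-oxo-5-[(2E)-pent-2-en-1-ylidene]cyclopent-2-en-1-yl]octanoate
Product: 13 methyl 8-[(1S,2R,3Z,5R)-2-hydroxy-4-oxo-3-[(2E)-pent-2-en-1-ylidene]-6-oxabicyclo[3.1.0]hexan-2-yl]octanoate (C2–C3 epoxide of 12, oxirane oxygen cis to the C4 hydroxyl)
Conditions: t-BuOOH (in decane), DBU, CH2Cl2, 0 °C
Reagents that add atoms: tert-butyl hydroperoxide, CC(C)(C)OO
Why: Weitz–Scheffer nucleophilic epoxidation: the peroxide anion should add to C3 of the strained, disubstituted endocyclic enone rather than to the trisubstituted exocyclic dienone, guided to the hydroxyl-bearing face by hydrogen bonding; the two new centres are temporary and are destroyed in step 8.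

Step 8
Reactants: 13 methyl 8-[(1S,2R,3Z,5R)-2-hydroxy-4-oxo-3-[(2E)-pent-2-en-1-ylidene]-6-oxabicyclo[3.1.0]hexan-2-yl]octanoate
Product: 15 methyl 8-[(1S,5Z)-3-bromo-1-hydroxy-4-oxo-5-[(2E)-pent-2-en-1-ylidene]cyclopent-2-en-1-yl]octanoate, via trans-bromohydrin 14 (not isolated)
Conditions: 48% aq HBr (1.5 equiv), THF, 0 °C, dark
Reagents that add atoms: hydrogen bromide, Br
Why: Acid-mediated opening of the α,β-epoxy ketone by bromide at the α carbon C2 (SN2, inversion) followed by E1cB-type loss of water from the α-bromo β-hydroxy ketone should give the α-bromo enone, the known conversion of epoxy ketones into α-halo enones; C4 is not involved.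

Compound list
1 | (E)-pent-2-enal | CC/C=C/C=O | starting material
2 | (E)-hex-3-en-1-yne | CC/C=C/C#C | intermediate
3 | succinic anhydride | O=C1CCC(=O)O1 | starting material
4 | 4-(ethylsulfanyl)-4-oxobutanoic acid | CCSC(=O)CCC(=O)O | intermediate
5 | S-ethyl 4-chloro-4-oxobutanethioate | CCSC(=O)CCC(=O)Cl | intermediate
6 | S-ethyl (E)-4-oxodec-7-en-5-ynethioate | CC/C=C/C#CC(=O)CCC(=O)SCC | intermediate
7 | methyl 8-bromooctanoate | COC(=O)CCCCCCCBr | starting material
8 | (8-methoxy-8-oxooctyl)zinc bromide | COC(=O)CCCCCCC[Zn]Br | intermediate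
9 | methyl (E)-9,12-dioxooctadec-15-en-13-ynoate | CC/C=C/C#CC(=O)CCC(=O)CCCCCCCC(=O)OC | intermediate
10 | methyl 8-[(1S,2Z)-1-{[diethoxy(methyl)silyl]oxy}-3-oxo-2-[(2E)-pent-2-en-1-ylidene]cyclopentyl]octanoate | CC/C=C/C=C1\C(=O)CC[C@@]1(O[Si](C)(OCC)OCC)CCCCCCCC(=O)OC | intermediate
11 | methyl 8-[(1S,2Z)-1-hydroxy-3-oxo-2-[(2E)-pent-2-en-1-ylidene]cyclopentyl]octanoate | CC/C=C/C=C1\C(=O)CC[C@@]1(O)CCCCCCCC(=O)OC | intermediate
12 | methyl 8-[(1S,5Z)-1-hydroxy-4-oxo-5-[(2E)-pent-2-en-1-ylidene]cyclopent-2-en-1-yl]octanoate | CC/C=C/C=C1\C(=O)C=C[C@@]1(O)CCCCCCCC(=O)OC | intermediate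
13 | methyl 8-[(1S,2R,3Z,5R)-2-hydroxy-4-oxo-3-[(2E)-pent-2-en-1-ylidene]-6-oxabicyclo[3.1.0]hexan-2-yl]octanoate (oxirane oxygen cis to the hydroxyl) | CC/C=C/C=C1\C(=O)[C@@H]2O[C@@H]2[C@@]1(O)CCCCCCCC(=O)OC | intermediate
14 | methyl 8-[(1R,2R,3S,5Z)-3-bromo-1,2-dihydroxy-4-oxo-5-[(2E)-pent-2-en-1-ylidene]cyclopentyl]octanoate (Br trans to the neighbouring OH, the two OH groups cis) | CC/C=C/C=C1\C(=O)[C@@H](Br)[C@H](O)[C@@]1(O)CCCCCCCC(=O)OC | intermediate
15 | methyl 8-[(1S,5Z)-3-bromo-1-hydroxy-4-oxo-5-[(2E)-pent-2-en-1-ylidene]cyclopent-2-en-1-yl]octanoate | CC/C=C/C=C1\C(=O)C(Br)=C[C@@]1(O)CCCCCCCC(=O)OC | target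

Total step count: 8
Longest linear sequence: 7 steps (steps 1, 3, 4, 5, 6, 7, 8, or equally steps 2 to 8)

Steps most likely to fail

Step 5. The bisphosphine on copper may discriminate poorly between the two faces of the C4 ketone, and a slow ring closure may let the hydrocuprated ynone be silylated or reduced further before it cyclises. The fallback sets out from 9 and comes back at 11. Asymmetric transfer hydrogenation of the ynone carbonyl alone with RuCl(p-cymene)[(S,S)-TsDPEN] in i-PrOH should give propargylic alcohol F1, since the dialkyl ketone is a poor substrate for this catalyst. Et3SiCl and imidazole then give triethylsilyl ether F2. Ni(cod)2, a P-chiral monophosphine and Et3SiH effect the established enantioselective reductive alkyne–ketone cyclisation (oxidative cyclisation to an oxanickelacycle, σ-bond metathesis with the silane, C–H reductive elimination, hence the same syn H/C4 geometry) to bis-silyl ether F3. Bu4NF gives diol F4, and MnO2 oxidises only the secondary allylic alcohol to deliver 11. The C1 carbinol centre of F1 is temporary, so either configuration converges.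

Step 7. The hydroperoxide may attack the exocyclic dienone instead of C3, or the base may cause the epoxide to migrate to the neighbouring alkoxide. The fallback sets out from 11 and comes back at 15, bypassing steps 6 to 8. Because only C2 of 11 can enolise, PhNMe3Br3 (2.1 equiv, THF, 0 °C to rt) should give gem-dibromo ketone F5, and DBU then removes HBr across C2–C3 to give 15 directly.

Step 8. HBr may ionise the tertiary allylic alcohol or equilibrate the exocyclic alkene geometry through reversible addition. The fallback sets out from 13 and comes back at 15. MgBr2·OEt2 in Et2O opens the oxirane at C2 without Brønsted acid to give bromohydrin 14 as an isolated compound. MsCl and Et3N convert its secondary hydroxyl into mesylate F6, and excess Et3N then effects E1cB elimination to 15.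

Further compounds
F1 | step 5 | methyl (12S,15E)-12-hydroxy-9-oxooctadec-15-en-13-ynoate | CC/C=C/C#C[C@@H](O)CCC(=O)CCCCCCCC(=O)OC
F2 | step 5 | methyl (12S,15E)-9-oxo-12-[(triethylsilyl)oxy]octadec-15-en-13-ynoate | CC/C=C/C#C[C@@H](O[Si](CC)(CC)CC)CCC(=O)CCCCCCCC(=O)OC
F3 | step 5 | methyl 8-[(1S,2E,3S)-2-[(2E)-pent-2-en-1-ylidene]-1,3-bis[(triethylsilyl)oxy]cyclopentyl]octanoate (butenyl chain cis to the CH–O carbon) | CC/C=C/C=C1\[C@@H](O[Si](CC)(CC)CC)CC[C@@]1(O[Si](CC)(CC)CC)CCCCCCCC(=O)OC
F4 | step 5 | methyl 8-[(1S,2E,3S)-1,3-dihydroxy-2-[(2E)-pent-2-en-1-ylidene]cyclopentyl]octanoate | CC/C=C/C=C1\[C@@H](O)CC[C@@]1(O)CCCCCCCC(=O)OC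
F5 | step 7 | methyl 8-[(1S,2Z)-4,4-dibromo-1-hydroxy-3-oxo-2-[(2E)-pent-2-en-1-ylidene]cyclopentyl]octanoate | CC/C=C/C=C1\C(=O)C(Br)(Br)C[C@@]1(O)CCCCCCCC(=O)OC
F6 | step 8 | methyl 8-[(1R,2R,3S,5Z)-3-bromo-1-hydroxy-2-[(methylsulfonyl)oxy]-4-oxo-5-[(2E)-pent-2-en-1-ylidene]cyclopentyl]octanoate | CC/C=C/C=C1\C(=O)[C@@H](Br)[C@H](OS(C)(=O)=O)[C@@]1(O)CCCCCCCC(=O)OC
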